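A closed, stirred vessel at constant temperature turns substrate into single ring and ring dimer, but in the midnight run at 40.0 min the three together leave 41.0% of the charge unread.

| flask | substrate | remark | time |
|---|---|---|---|
| midnight | 1 M | run made earlier |  |
| dawn | 2.2 M | run made earlier |  |
| flask | 1.5 M |  | 1.0 h |

| run | time / min | single ring / % | ring dimer / % | substrate / % |
|---|---|---|---|---|
| midnight | 3.00 | 8 | 2 | 70 |
| midnight | 10.0 | 21 | 1 | 37 |
| midnight | 15.0 | 21 | 5 | 28 |
| midnight | 25.0 | 30 | 16 | 16 |
| midnight | 40.0 | 28 | 23 | 8 |
| dawn | 3.00 | 8 | 0 | 57 |
| dawn | 10.0 | 15 | 8 | 28 |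
| dawn | 15.0 | 13 | 11 | 19 |
| dawn | 25.0 | 17 | 17 | 12 |
| dawn | 40.0 | 20 | 25 | 9 |

(readings scatter by 2 percentage points)

- percent here means substrate units held: one ring dimer counts as two
- the earlier runs were read with a standard deviation of 2 percentage points

1. concentration of single ring at 1.0 h, in M
2. concentration of ring dimer at 1.0 h, in M

I read the pace of ring dimer. From 10.0 min to 25.0 min the two runs gain 12 points of the charge on average. In the next 15.0 min they gain 7.5 points. Each gain carries about 2 points.

At 40.0 min the runs average 24.0%, and I take that for this flask, whose charge lies between theirs. One ring dimer holds two units. If the gain stopped there, this flask would hold 0.180 M. If the pace held, it would reach 34.0%, or 0.255 M. The later gain is smaller than the earlier but larger than its scatter, so I place the flask between these.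

In these readings the later window keeps 0.625 of the earlier gain, so I read a pace that halves in 22.1 min. I call this the fade time, an apparent first-order half-life. If each further window keeps that share, the sum leaves 12 points to come after 40.0 min, and 6.7 points of that still unmade at 1.0 h. So I expect 29.8%, or 0.224 M.

The forecast reasons that “Ring dimer grows about 0.45%/min” and gives 0.25 M of ring dimer, above my figure, with 0.4 M of single ring.

The flask at 1.0 h holds 0.362 M of single ring and 0.210 M of ring dimer, which is 28.0% of the charge against my 29.8%.

    open dimer → ring dimer (k = 5.50 × 10⁻⁴ /s)
    substrate + single ring → side product (k = 4.30 × 10⁻⁴ /M/s)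
    substrate + open dimer → open trimer (k = 0.00110 /M/s)
    2 substrate → open dimer (k = 6.80 × 10⁻⁴ /M/s)
    substrate ⇌ single ring (K = 7.70, k = 5.70 × 10⁻⁴ /s)

Now I read the same flask at 2.5 h. My reckoning keeps 6.7 points unmade after 1.0 h, and by the fade time 6.3 points of it falls within the next 1.50 h. Added to the simulated 28.0%, this gives 34.3%, or 0.257 M. That flask reads 32.7%, which is 0.246 M of ring dimer.

(The data stem from a simulated flask on assumed constants, and the scatter is random.)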